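**Retrosynthetic overview**

- The strategy rests on ring A of the chromone (C4a, C5, C6, C7, C8, C8a). Its oxygens on C5, C7 and C8a alternate with the methyl-bearing C6 and C8, and C4a carries the C4 acyl carbon. This is the pattern that a linear 2,4-dimethyl-3,5,7,9-tetraoxo ester gives on Claisen condensation.
- Ring C is opened first at O1–C2 (cyclodehydration), which leads back to an ortho-hydroxyaryl 1,3-diketone.
- Ring A is then opened at C4a–C8a (Claisen fold). The chain is stored as a 4-hydroxy-3,5-dimethyl-2-pyranone that carries a 2,4-dioxotetracosyl side chain.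
- The side chain is cut at C4–C4a into the dianion of 4-hydroxy-3,5,6-trimethyl-2-pyranone and a ketal-protected methyl 3-oxotricosanoate. These come from methyl 2-methyl-3-oxopentanoate and from henicosanoic acid plus Meldrum's acid.
- Ring order in the forward direction: auxiliary pyranone (lactone), then benzene ring A, then pyranone ring C.

Key step: step 7

Remark on the chemistry: chromone numbering of the target (O1, C2, C3, C4, C4a, C5 to C8, C8a) is used for atoms throughout. All β-dicarbonyl compounds are drawn as keto forms although they exist largely as enols or metal chelates. The target is achiral.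

**Step 1**
Reactants: 1 methyl 2-methyl-3-oxopentanoate
Product: 3 methyl 2,4-dimethyl-3,5-dioxohexanoate, via dilithium dienolate of methyl 2-methyl-3-oxopentanoate 2 (not isolated)
Conditions: LiN(i-Pr)2 (2.2 equiv), THF, −78 → 0 °C; MeC(O)N(OMe)Me, −78 → 0 °C; then 1 M HCl
Reagents that add atoms: N-methoxy-N-methylacetamide, CC(=O)N(C)OC
Why: γ-Selective C-acylation of a β-keto ester dianion by a Weinreb amide (Weinreb ketone synthesis); the second deprotonation makes C4 of the ester the most nucleophilic site, the amide transfers only one acetyl group because the ketone is released on acidic work-up, and the two stereocentres of 3 form unselectively but both become sp2 carbons in step 2.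

**Step 2**
Reactants: 3 methyl 2,4-dimethyl-3,5-dioxohexanoate
Product: 4 4-hydroxy-3,5,6-trimethyl-2H-pyran-2-one
Conditions: DBU (2 equiv), toluene, 80 °C; then 1 M HCl
Reagents that add atoms: none
Why: Base-mediated lactonisation of a 3,5-dioxo ester, in which the enolate oxygen of the C5 ketone attacks the methyl ester (6-exo-trig) and methanol is lost, the standard entry to 4-hydroxy-2-pyranones.

**Step 3**
Reactants: 5 henicosanoic acid; 6 Meldrum's acid (2,2-dimethyl-1,3-dioxane-4,6-dione)
Product: 8 methyl 3-oxotricosanoate, via 5-(1-hydroxyhenicosylidene)-2,2-dimethyl-1,3-dioxane-4,6-dione 7 (not isolated)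
Conditions: DCC, DMAP, CH2Cl2, 0 °C → rt; filter, acid wash, solvent switch; then MeOH, reflux
Reagents that add atoms: methanol, CO
Why: DMAP-mediated C-acylation of Meldrum's acid by the DCC-activated acid, followed by methanolysis with loss of acetone and CO2, is the standard two-carbon homologation of a carboxylic acid to a methyl β-keto ester.

**Step 4**
Reactants: 8 methyl 3-oxotricosanoate
Product: 9 methyl 2-(2-icosyl-1,3-dioxolan-2-yl)acetate
Conditions: HOCH2CH2OH (5 equiv), TsOH·H2O (cat.), toluene, reflux, Dean–Stark
Reagents that add atoms: ethylene glycol, OCCO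
Why: Acid-catalysed ketalisation driven by azeotropic removal of water converts only the ketone, which masks the future C2 carbonyl and leaves the ester as the single electrophilic site for step 5.

**Step 5**
Reactants: 4 4-hydroxy-3,5,6-trimethyl-2H-pyran-2-one; 9 methyl 2-(2-icosyl-1,3-dioxolan-2-yl)acetate
Product: 11 4-hydroxy-6-[3-(2-icosyl-1,3-dioxolan-2-yl)-2-oxopropyl]-3,5-dimethyl-2H-pyran-2-one, via dilithium dianion of the trimethylpyranone 10 (not isolated)
Conditions: 4 (2.2 equiv), LiN(i-Pr)2 (4.4 equiv), THF, −78 → −20 °C; 9 in THF, −78 → 0 °C; then cold 1 M HCl to pH 3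
Reagents that add atoms: none
Why: Claisen-type C-acylation of a 4-hydroxy-6-methyl-2-pyranone dianion by an ester; the second deprotonation occurs at the 6-methyl group, the only C–H conjugated through C5=C6 to the ring carbonyl system, and the excess dianion takes up the acidic proton of the 2-oxoalkyl product, forming the C4–C4a bond.

**Step 6**
Reactants: 11 4-hydroxy-6-[3-(2-icosyl-1,3-dioxolan-2-yl)-2-oxopropyl]-3,5-dimethyl-2H-pyran-2-one
Product: 12 6-(2,4-dioxotetracosyl)-4-hydroxy-3,5-dimethyl-2H-pyran-2-one
Conditions: 1 M HCl, THF, 40 °C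
Reagents that add atoms: water, O
Why: Acid-catalysed hydrolysis of the dioxolane releases the ketone, and the 5-methyl group blocks acid-driven aldol closure of pyranone C5 onto the side chain, so the polyketone should survive.

**Step 7**
Reactants: 12 6-(2,4-dioxotetracosyl)-4-hydroxy-3,5-dimethyl-2H-pyran-2-one
Product: 14 1-(2,4,6-trihydroxy-3,5-dimethylphenyl)tricosane-1,3-dione, via methyl 2,4-dimethyl-3,5,7,9-tetraoxononacosanoate 13 (not isolated)
Conditions: Mg(OMe)2 (8 equiv), degassed MeOH–THF, reflux, argon; then cold 1 M HCl
Reagents that add atoms: none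
Why: Methoxide from Mg(OMe)2 adds to the lactone carbonyl (C8a) of the magnesium pyranonate and opens it to tetraketo ester 13, held as a magnesium polyenolate chelate; the C4a carbanion, flanked by the C4 and C5 carbonyls, then attacks the C8a ester carbonyl, methoxide leaves, and enolisation of the cyclohexanetrione gives aromatic ring A. The closest known reaction type is the Mg(OMe)2-induced intramolecular Claisen (Dieckmann-type) cyclisation of 6-(2-oxoalkyl)- and 6-(2,4-dioxoalkyl)-4-hydroxy-2-pyranones to acylphloroglucinols. Ring A closes in the 6-exo-trig mode (6-enolendo-exo-trig with respect to the C5 enolate), which is favoured. No stereocentre is formed. The step needs the Claisen fold (C4a onto C8a) to win over the aldol fold (C3 onto the C7 carbonyl): the C7 ketone lies between the methyl-bearing C6 and C8 and is shielded, the hard magnesium counter-ion holds the chain as chelated enolates that favour acylation at the ester over addition to a ketone, and aromatisation to the magnesium phloroglucinolate makes the Claisen product the thermodynamic sink. The pyranone keeps the C7 and C8a carbonyls masked and both C-methyl groups in place until this step, and partial closure of ring C on work-up would be harmless because step 8 completes it.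

**Step 8**
Reactants: 14 1-(2,4,6-trihydroxy-3,5-dimethylphenyl)tricosane-1,3-dione
Product: 15 5,7-dihydroxy-2-icosyl-6,8-dimethyl-4H-chromen-4-one
Conditions: conc. HCl (cat.), AcOH, 90 °C
Reagents that add atoms: none
Why: Acid-catalysed cyclodehydration of an ortho-hydroxyaryl 1,3-diketone (the closing stage of a Baker–Venkataraman chromone synthesis); a phenolic OH next to the acyl group adds to the C2 ketone in a 6-exo-trig closure of O1–C2 and water is lost to give ring C, and because ring A is symmetric both ortho hydroxyls lead to the same chromone.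

**Compound list**

1 | methyl 2-methyl-3-oxopentanoate (racemic) | CCC(=O)C(C)C(=O)OC | starting material
2 | dilithium dienolate of methyl 2-methyl-3-oxopentanoate (deprotonated at C2 and C4) | CC=C([O-])C(C)=C([O-])OC.[Li+].[Li+] | intermediate
3 | methyl 2,4-dimethyl-3,5-dioxohexanoate (mixture of diastereomers and tautomers) | CC(=O)C(C)C(=O)C(C)C(=O)OC | intermediate
4 | 4-hydroxy-3,5,6-trimethyl-2H-pyran-2-one | Cc1oc(=O)c(C)c(O)c1C | intermediate
5 | henicosanoic acid | CCCCCCCCCCCCCCCCCCCCC(=O)O | starting material
6 | Meldrum's acid (2,2-dimethyl-1,3-dioxane-4,6-dione) | CC1(C)OC(=O)CC(=O)O1 | starting material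
7 | 5-(1-hydroxyhenicosylidene)-2,2-dimethyl-1,3-dioxane-4,6-dione | CCCCCCCCCCCCCCCCCCCCC(O)=C1C(=O)OC(C)(C)OC1=O | intermediate
8 | methyl 3-oxotricosanoate | CCCCCCCCCCCCCCCCCCCCC(=O)CC(=O)OC | intermediate
9 | methyl 2-(2-icosyl-1,3-dioxolan-2-yl)acetate | CCCCCCCCCCCCCCCCCCCCC1(CC(=O)OC)OCCO1 | intermediate
10 | dilithium dianion of 4-hydroxy-3,5,6-trimethyl-2H-pyran-2-one (4-olate, 6-methylide) | [CH2-]c1oc(=O)c(C)c([O-])c1C.[Li+].[Li+] | intermediate
11 | 4-hydroxy-6-[3-(2-icosyl-1,3-dioxolan-2-yl)-2-oxopropyl]-3,5-dimethyl-2H-pyran-2-one | CCCCCCCCCCCCCCCCCCCCC1(CC(=O)Cc2oc(=O)c(C)c(O)c2C)OCCO1 | intermediate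
12 | 6-(2,4-dioxotetracosyl)-4-hydroxy-3,5-dimethyl-2H-pyran-2-one | CCCCCCCCCCCCCCCCCCCCC(=O)CC(=O)Cc1oc(=O)c(C)c(O)c1C | intermediate
13 | methyl 2,4-dimethyl-3,5,7,9-tetraoxononacosanoate (magnesium chelate in the flask, mixture of stereoisomers) | CCCCCCCCCCCCCCCCCCCCC(=O)CC(=O)CC(=O)C(C)C(=O)C(C)C(=O)OC | intermediate
14 | 1-(2,4,6-trihydroxy-3,5-dimethylphenyl)tricosane-1,3-dione | CCCCCCCCCCCCCCCCCCCCC(=O)CC(=O)c1c(O)c(C)c(O)c(C)c1O | intermediate
15 | 5,7-dihydroxy-2-icosyl-6,8-dimethyl-4H-chromen-4-one | CCCCCCCCCCCCCCCCCCCCc1cc(=O)c2c(O)c(C)c(O)c(C)c2o1 | target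

**Step count**

Total step count: 8.
Longest linear sequence: 6 steps (steps 3, 4, 5, 6, 7, 8 from henicosanoic acid; the pyranone branch through steps 1, 2, 5, 6, 7, 8 is equally long).

**Steps most likely to fail**

1. Step 7. The chain may fold in the aldol sense (C3 onto the C7 carbonyl), methoxide may cleave the exposed β-diketone by retro-Claisen reaction, and the hindered, anionic lactone may open slowly. The fallback folds before the terminal ketone is unmasked; it sets out from 11 and comes back to the route at 14, which is carried on in the same pot to 15. Mg(OMe)2 in MeOH–THF at reflux would open 11 to methyl 8-(2-icosyl-1,3-dioxolan-2-yl)-2,4-dimethyl-3,5,7-trioxooctanoate F1. In F1 C2 is still a ketal, so C3 is only singly activated and no β-diketone is offered to methoxide. Claisen closure of C4a onto C8a would give 2-(2-icosyl-1,3-dioxolan-2-yl)-1-(2,4,6-trihydroxy-3,5-dimethylphenyl)ethan-1-one F2. Concentrated HCl in aqueous acetic acid at 90 °C would then hydrolyse the dioxolane to 14 and cyclodehydrate it as in step 8. Step 6 is then not needed.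

2. Step 5. The dianion may act as a base toward the α-CH2 of the ester and trigger β-elimination that opens the dioxolane, proton transfer from the product may consume the nucleophile, and the long-chain ester may dissolve poorly at low temperature. The fallback adds the chain one acyl unit at a time without any β-alkoxy ester; it sets out from 4 and comes back at 12. Dianion 10 would be acetylated with N-methoxy-N-methylacetamide to 4-hydroxy-3,5-dimethyl-6-(2-oxopropyl)-2H-pyran-2-one F3. LiN(i-Pr)2 (3.3 equiv) in THF would convert F3 into its trilithium trianion F4, deprotonated at the 4-OH, the side-chain CH2 and the terminal CH3. F4, used in excess, would be acylated at the terminal carbon by methyl henicosanoate F5 (from 5, MeOH, H2SO4 cat., reflux) to give 12 directly after acidic work-up. Steps 3, 4 and 6 are then not needed.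

3. Step 1. Acylation may occur on oxygen or at C2 in competition with C4, the second deprotonation at the secondary γ-carbon may be incomplete, and the product may be acylated again. The fallback replaces the acylation by an aldol addition and an oxidation; it sets out from 1 and comes back at 3. Dianion 2 would add to acetaldehyde in THF at −78 °C to give methyl 5-hydroxy-2,4-dimethyl-3-oxohexanoate F6 as a mixture of diastereomers. Oxidation of F6 with Dess–Martin periodinane in CH2Cl2 at rt would give 3.

**Further compounds**

F1 | step 7 | methyl 8-(2-icosyl-1,3-dioxolan-2-yl)-2,4-dimethyl-3,5,7-trioxooctanoate | CCCCCCCCCCCCCCCCCCCCC1(CC(=O)CC(=O)C(C)C(=O)C(C)C(=O)OC)OCCO1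
F2 | step 7 | 2-(2-icosyl-1,3-dioxolan-2-yl)-1-(2,4,6-trihydroxy-3,5-dimethylphenyl)ethan-1-one | CCCCCCCCCCCCCCCCCCCCC1(CC(=O)c2c(O)c(C)c(O)c(C)c2O)OCCO1
F3 | step 5 | 4-hydroxy-3,5-dimethyl-6-(2-oxopropyl)-2H-pyran-2-one | CC(=O)Cc1oc(=O)c(C)c(O)c1C
F4 | step 5 | trilithium trianion of 4-hydroxy-3,5-dimethyl-6-(2-oxopropyl)-2H-pyran-2-one | [CH2-]C(=O)[CH-]c1oc(=O)c(C)c([O-])c1C.[Li+].[Li+].[Li+]
F5 | step 5 | methyl henicosanoate | CCCCCCCCCCCCCCCCCCCCC(=O)OC
F6 | step 1 | methyl 5-hydroxy-2,4-dimethyl-3-oxohexanoate (mixture of diastereomers) | CC(O)C(C)C(=O)C(C)C(=O)OC
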